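## Analysis of the target

The target is a ternaphthalene with three naphthalene units joined by two aryl–aryl bonds. The central unit (ring B) is an 8-methoxynaphthalen-1-ol. It carries one 4-hydroxy-5-methoxynaphthalen-1-yl group at C2, ortho to its hydroxyl (ring A), and a second, identical one at C4, para to its hydroxyl (ring C). There is no stereocentre. The two biaryl axes, B-C2–A-C1 and the more hindered 1,1'-binaphthyl-type axis B-C4–C-C1, are drawn without descriptors, so no stereocontrol is required. The sensitive groups are the three peri-methoxy naphthols: they are electron-rich and oxidise readily in air and base, and a methoxy group peri to a hydroxyl is open to chelation-assisted cleavage by strong Lewis acids. The difficulty lies in placing two bulky, constitutionally identical naphthyl groups selectively at the ortho and para positions of ring B. Each of the three rings must also end with one free hydroxyl and one methyl ether in a fixed peri relationship. The strategy rests on ring A: its C2 and C3 carry only hydrogen between C1, which is bonded to B-C2, and C4–OH. The A-C1=C2 bond can therefore be formed by olefin metathesis of a 1,1-diarylethene with an allyl ketone placed ortho to the methoxy group. The hindered B-C2–A-C1 bond then never has to be made by a biaryl coupling.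

## Retrosynthetic reasoning

**22 ← 21.** The free naphthols are the oxidation-prone part of 22, so the last operation should only uncover them. The two O–benzyl bonds at ring B O1 and ring C O4 are cut. The forward step is a hydrogenolysis, and 21 contains no other reducible function.

**21 ← 18 + 20.** The bond B-C4–C-C1 is cut. Ring C sits para to the ring B oxygen, where a naphthol is halogenated most readily. A bromine placed there at the start can be carried through the sequence and exchanged for a finished naphthalene at the end. The forward reaction is a Suzuki coupling of bromide 18 with boronate 20, which has to join two naphthalene α-positions. Boronate 20 goes back by borylation to bromide 19 and by O-benzylation to bromonaphthol 3, the same intermediate from which ring B is built.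

**18 ← 17 ← 16 (key disconnection).** Naphthol 18 is first written as its keto tautomer 17, a naphthalen-1(2H)-one. Its only non-aromatic C=C is A-C1=C2, between the carbon bonded to ring B and a CH2 group. Cutting this olefin and capping both ends with methylene groups gives diene 16, which holds a but-3-enoyl group and a 1-arylethenyl group ortho to each other on a methoxybenzene. The cut is made here because A-C2 and A-C3 are unsubstituted, so both olefin partners are as simple as possible. It also turns the hindered biaryl bond at B-C2 into an ordinary bond from B-C2 to an open-chain sp2 carbon. The forward reaction must close the six-membered ring before the allyl double bond moves into conjugation with the ketone.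

**16 ← 15 ← 12 + 13.** The ketone is taken back to carbinol 15, and the bond between the carbinol carbon and the allyl CH2 is cut to give aldehyde 12 and allylboronate 13. The β,γ-unsaturated ketone is the most labile function in the route, so it is generated in the last step before the ring closure.

**12 ← 11 ← 10.** The formyl group is masked as the cyclic acetal 11, and the terminal methylene of the diarylethene is removed to give diaryl ketone 10 (Wittig retron). Olefination is preferred to dehydration of a tertiary carbinol, because a diarylmethyl cation beside the acetal would be intercepted by its oxygen.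

**10 ← 9 ← 5 + 8, and 8 ← 7 ← 6.** The bond between the carbonyl carbon and the methoxyphenyl ring is cut, giving naphthaldehyde 5 and aryl Grignard reagent 8; the carbinol 9 is then oxidised. Reagent 8 comes from acetal 7 and this from aldehyde 6. In 6 the formyl group lies between bromine and methoxy, which is exactly the pattern ring A needs: the formyl carbon becomes A-C4, the brominated carbon A-C8a and the methoxy carbon A-C5. An aldehyde is used as acceptor because it cannot be enolised by the hindered aryl nucleophile.

**5 ← 4 ← 3.** The O-benzyl bond is cut, then the bond B-C2–CHO. The forward reaction is an ortho-formylation directed by the naphthoxide oxygen. C2 is the only ortho position, and the para position is already occupied by bromine.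

**3 ← 2 ← 1.** The C4–Br bond is cut (para-bromination of naphthol 2), then one O–methyl bond (monomethylation of diol 1). The symmetric diol is desymmetrised in the first step because the remaining hydroxyl, hydrogen-bonded to the new peri ether, is much less acidic.

## Alternatives that were turned down

**Alternative 1:** The methoxy-bearing outer rings of A and C are both disconnected at C5–C4a. This leads to diacid A2, in which ring B carries two benzyloxyphenyl groups, each with a 3-carboxyprop-1-enyl arm ortho to the biaryl bond. In the forward key step A2 is heated under acetylating cyclodehydration conditions (carboxylic anhydride with its sodium salt). Each arm passes through a mixed anhydride to a dienylketene, which undergoes six-electron electrocyclisation onto the neighbouring arene carbon and is trapped as the naphthyl acetate A1.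
- For it: it uses the symmetry of the target fully. Both outer rings form in one operation, the two arms come from one twofold olefination, and the teraryl core needs only a double coupling of a simple phenylboronate with no ortho/para differentiation. On these points it is stronger than the chosen route, which builds rings A and C by different chemistry.
- Against it: the new rings emerge as acetates, not methyl ethers. Three steps follow A1 (acetate cleavage, twofold methylation in the presence of three benzyl ethers, threefold hydrogenolysis), against two after the chosen key step.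
- Against it: each closure must occur at the arene carbon flanked by the benzyloxy group. It needs the cis-styryl geometry or prior isomerisation at about 140 °C, and it must succeed twice on a congested teraryl.
- In exchange, the chosen strategy has every methoxy group in place from the first steps and closes its ring at 80 °C in a neutral medium.

**Alternative 2:** The phenol ring of ring B is disconnected at B-C2–C3. The precursor is triene A4, a cyclohexenone from a six-membered 1,3-diketone that carries a silyl dienol ether arm with ring A and a 1-arylethenyl arm with ring C. Heating A4 closes B-C2–C3 by disrotatory six-electron electrocyclisation, and a quinone oxidant in the same pot removes the hydrogens at C2 and C3 to give tetralone A3.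
- For it: both naphthyl groups arrive as intact units on open-chain carbons, so no hindered biaryl coupling is needed. This is stronger than the chosen route, whose step 14 is such a coupling. The two oxygens of ring B are also differentiated from the start as silyl ether and ketone.
- Against it: in A3 the second ring of B is still a cyclohexanone. It must be dehydrogenated to a naphthol by an oxidant in the presence of two electron-rich benzyloxy(methoxy)naphthalenes, then methylated, desilylated and debenzylated, which makes four steps after the key step.
- Against it: A4 is very congested at the terminus that bears ring A. Its enol silylation must be regioselective in a vinylogous tricarbonyl system, and the hot quinone oxidant can attack the electron-rich arenes.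
- In exchange, the chosen strategy takes ring B from a naphthalene that is already aromatic, needs no oxidant-driven aromatisation and is shorter.

**Alternative 3:** The phenol rings of A and C are each disconnected at C1–C8a and C4–C4a. This gives bis-diene A6, in which ring B carries two 1,4-bis(silyloxy)buta-1,3-dien-1-yl arms (tert-butyldimethylsilyl assumed), and two molecules of 3-methoxybenzyne A7. In the forward step A7, released from a halogenated aryl sulfonate by an alkyllithium at -78 °C, adds twice in [4+2] fashion. The cycloadducts lose silanol on hydrolytic work-up and aromatise to the bis-naphthol A5.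
- For it: this is the shortest plan. A5 is one hydrogenolysis away from 22, and both outer rings with their methoxy groups form in one flask. In step economy after the key step it beats the chosen route.
- Against it: both partners are unsymmetrical, and the methoxy group must end up peri to the new hydroxyl in both cycloadditions. The silyloxy groups at the two diene termini largely cancel the electronic bias, so only the steric difference between the termini remains to control orientation.
- Against it: A6 is a fourfold silyl enol ether of a bis-1,4-dicarbonyl compound. Its diene geometries must allow the s-cis conformation, it is hydrolytically labile, and it is exposed to an alkyllithium and to the ene and [2+2] reactivity of A7.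
- In exchange, the chosen strategy fixes every substituent position through the substitution pattern of aldehyde 6 and bromonaphthol 3, so its key step raises no regiochemical question.

Key step: step 11

## Route

Assumption: the two biaryl axes of the target carry no descriptors, so 22 is prepared without axial control, and the carbinol centres of 9 and 15 are racemic and are removed again.

Step 1
Reactants: 1 naphthalene-1,8-diol
Product: 2 8-methoxynaphthalen-1-ol
Conditions: MeI (1.05 equiv), K2CO3, acetone, reflux
Reagents that add atoms: iodomethane, CI
Why: Williamson monoalkylation; after the first O-methylation the remaining hydroxyl is hydrogen-bonded to the peri methoxy oxygen and is far less acidic, so one equivalent of MeI should stop at the monoether.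

Step 2
Reactants: 2 8-methoxynaphthalen-1-ol
Product: 3 4-bromo-8-methoxynaphthalen-1-ol
Conditions: NBS (1.0 equiv), MeCN, -20 → 0 °C
Reagents that add atoms: N-bromosuccinimide, O=C1CCC(=O)N1Br
Why: Electrophilic aromatic bromination; the free hydroxyl activates its own ring much more strongly than the methoxy group activates the other, and NBS in MeCN attacks 1-naphthols at the para position C4.

Step 3
Reactants: 3 4-bromo-8-methoxynaphthalen-1-ol
Product: 4 4-bromo-1-hydroxy-8-methoxynaphthalene-2-carbaldehyde
Conditions: MgCl2, Et3N, (CH2O)n, MeCN, reflux; 1 M HCl work-up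
Reagents that add atoms: paraformaldehyde (as formaldehyde), C=O
Why: Magnesium-mediated ortho-formylation (Casnati–Skattebøl): the magnesium naphthoxide delivers coordinated formaldehyde to the ortho carbon and a second formaldehyde oxidises the resulting benzylic alkoxide by hydride transfer. C2 is the only ortho position and C4 is blocked by bromine, so the carbon substituent can only enter at B-C2.

Step 4
Reactants: 4 4-bromo-1-hydroxy-8-methoxynaphthalene-2-carbaldehyde
Product: 5 1-(benzyloxy)-4-bromo-8-methoxynaphthalene-2-carbaldehyde
Conditions: BnBr, K2CO3, DMF, 50 °C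
Reagents that add atoms: benzyl bromide, BrCc1ccccc1
Why: Williamson ether synthesis on a salicylaldehyde-type naphthol with a non-enolisable aldehyde. The benzyl ether should withstand the organomagnesium, ylide, oxidation and metathesis steps and is removed at the end by hydrogenolysis.

Step 5
Reactants: 6 2-bromo-6-methoxybenzaldehyde
Product: 7 2-(2-bromo-6-methoxyphenyl)-1,3-dioxolane
Conditions: HOCH2CH2OH, p-TsOH (cat.), PhMe, reflux, Dean–Stark
Reagents that add atoms: ethane-1,2-diol, OCCO
Why: Acid-catalysed acetalisation driven by azeotropic removal of water; masking the formyl group allows the aryl bromide to be converted into a Grignard reagent.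

Step 6
Reactants: 7 2-(2-bromo-6-methoxyphenyl)-1,3-dioxolane; 5 1-(benzyloxy)-4-bromo-8-methoxynaphthalene-2-carbaldehyde
Product: 9 [1-(benzyloxy)-4-bromo-8-methoxynaphthalen-2-yl][2-(1,3-dioxolan-2-yl)-3-methoxyphenyl]methanol (racemic), via aryl Grignard reagent 8 (not isolated)
Conditions: 7, Mg, THF, reflux; then 5, THF, 0 °C → rt; aq. NH4Cl
Reagents that add atoms: none
Why: Magnesium insertion gives the ortho-acetal aryl Grignard reagent, which adds to the non-enolisable aldehyde; an aryl Grignard reagent does not exchange with the naphthyl bromide at these temperatures. The carbinol centre forms racemic and is removed in step 7.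

Step 7
Reactants: 9 [1-(benzyloxy)-4-bromo-8-methoxynaphthalen-2-yl][2-(1,3-dioxolan-2-yl)-3-methoxyphenyl]methanol
Product: 10 [1-(benzyloxy)-4-bromo-8-methoxynaphthalen-2-yl][2-(1,3-dioxolan-2-yl)-3-methoxyphenyl]methanone
Conditions: Dess–Martin periodinane, NaHCO3, CH2Cl2, rt
Reagents that add atoms: none
Why: Dess–Martin oxidation of a doubly benzylic secondary alcohol; the NaHCO3 buffer keeps the dioxolane intact.

Step 8
Reactants: 10 [1-(benzyloxy)-4-bromo-8-methoxynaphthalen-2-yl][2-(1,3-dioxolan-2-yl)-3-methoxyphenyl]methanone
Product: 12 2-{1-[1-(benzyloxy)-4-bromo-8-methoxynaphthalen-2-yl]ethenyl}-6-methoxybenzaldehyde, via alkene acetal 11 (not isolated)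
Conditions: MePPh3Br, KOtBu, THF, 0 °C → reflux; then 1 M HCl, THF, rt
Reagents that add atoms: methyltriphenylphosphonium bromide, C[P+](c1ccccc1)(c1ccccc1)c1ccccc1.[Br-]; water, O
Why: Wittig methylenation of a non-enolisable diaryl ketone, followed in the same flask by mild acid hydrolysis of the aryl dioxolane. The olefination forms the 1,1-diarylethene without a carbocation that the neighbouring acetal oxygen could trap, and dilute acid at room temperature should not protonate the twisted diarylethene.

Step 9
Reactants: 12 2-{1-[1-(benzyloxy)-4-bromo-8-methoxynaphthalen-2-yl]ethenyl}-6-methoxybenzaldehyde; 13 2-allyl-4,4,5,5-tetramethyl-1,3,2-dioxaborolane (allylboronic acid pinacol ester)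
Product: 15 1-(2-{1-[1-(benzyloxy)-4-bromo-8-methoxynaphthalen-2-yl]ethenyl}-6-methoxyphenyl)but-3-en-1-ol (racemic), via homoallyl pinacol borate 14 (not isolated)
Conditions: 13, PhMe, 60 °C; then H2O, rt
Reagents that add atoms: none
Why: Allylboration of an aldehyde through a closed six-membered chair transition state; it needs neither base nor Lewis acid, so the aryl bromide and the diarylethene are untouched, and water cleaves the borate ester. The carbinol centre is racemic and is removed in step 10.

Step 10
Reactants: 15 1-(2-{1-[1-(benzyloxy)-4-bromo-8-methoxynaphthalen-2-yl]ethenyl}-6-methoxyphenyl)but-3-en-1-ol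
Product: 16 1-(2-{1-[1-(benzyloxy)-4-bromo-8-methoxynaphthalen-2-yl]ethenyl}-6-methoxyphenyl)but-3-en-1-one
Conditions: Dess–Martin periodinane, NaHCO3, CH2Cl2, 0 °C
Reagents that add atoms: none
Why: Dess–Martin oxidation of a homoallylic alcohol under buffered, non-basic conditions should give the β,γ-unsaturated ketone without moving the double bond. Compound 16 is taken on at once, without storage or prolonged contact with silica.

Step 11
Reactants: 16 1-(2-{1-[1-(benzyloxy)-4-bromo-8-methoxynaphthalen-2-yl]ethenyl}-6-methoxyphenyl)but-3-en-1-one
Product: 18 4-[1-(benzyloxy)-4-bromo-8-methoxynaphthalen-2-yl]-8-methoxynaphthalen-1-ol, via naphthalen-1(2H)-one 17 (not isolated)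
Conditions: RuCl2(H2IMes)(=CH-C6H4-2-O-i-Pr) (5 mol %), 1,4-benzoquinone (10 mol %), PhMe (0.01 M), 80 °C, Ar
Reagents that add atoms: none
Why: The second-generation Hoveyda–Grubbs catalyst releases a ruthenium alkylidene that loads on the unhindered monosubstituted alkene of the allyl ketone, since the 1,1-diarylethene is too hindered to initiate. The resulting Ru=CH–CH2–C(=O)Ar adds intramolecularly across the diarylethene to a ruthenacyclobutane, whose cycloreversion forms A-C1=C2 and expels Ru=CH2, which leaves as ethylene on turnover. The closest known reaction type is the ring-closing metathesis of 1-(2-alkenylaryl)but-3-en-1-ones to naphthalen-1(2H)-ones and 1-naphthols, together with closures onto α-arylstyrenes that give trisubstituted cyclic styrenes. One ring is closed: the six-membered phenol ring of ring A, by ring-closing metathesis between two alkenes held ortho to each other on the methoxybenzene. Ketone 17 then enolises to the aromatic naphthol 18, which makes the closure irreversible. No stereocentre is formed. The step needs metathesis to outrun migration of the allyl double bond into conjugation, because the crotonyl isomer would close a five-membered ring; the neutral degassed medium and 1,4-benzoquinone, which intercepts ruthenium hydrides, should secure this. It also needs ring closure to beat dimerisation, which high dilution and the ortho arrangement of the two alkenes should secure. The aryl bromide and the benzyl ether are inert to the alkylidene.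

Step 12
Reactants: 3 4-bromo-8-methoxynaphthalen-1-ol
Product: 19 1-(benzyloxy)-4-bromo-8-methoxynaphthalene
Conditions: BnBr, K2CO3, DMF, 50 °C
Reagents that add atoms: benzyl bromide, BrCc1ccccc1
Why: Williamson ether synthesis; the naphthol is protected with the same group as in ring B, so that one hydrogenolysis frees both at the end.

Step 13
Reactants: 19 1-(benzyloxy)-4-bromo-8-methoxynaphthalene
Product: 20 2-[4-(benzyloxy)-5-methoxynaphthalen-1-yl]-4,4,5,5-tetramethyl-1,3,2-dioxaborolane
Conditions: B2pin2, PdCl2(dppf), KOAc, 1,4-dioxane, 90 °C
Reagents that add atoms: bis(pinacolato)diboron, CC1(C)OB(OC1(C)C)B1OC(C)(C)C(C)(C)O1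
Why: Miyaura borylation: oxidative addition of the aryl bromide to zerovalent palladium, acetate-assisted transmetalation from the diboron reagent and reductive elimination. The weak base KOAc should keep the product from coupling with unreacted bromide.

Step 14
Reactants: 18 4-[1-(benzyloxy)-4-bromo-8-methoxynaphthalen-2-yl]-8-methoxynaphthalen-1-ol; 20 2-[4-(benzyloxy)-5-methoxynaphthalen-1-yl]-4,4,5,5-tetramethyl-1,3,2-dioxaborolane
Product: 21 4-{1-(benzyloxy)-4-[4-(benzyloxy)-5-methoxynaphthalen-1-yl]-8-methoxynaphthalen-2-yl}-8-methoxynaphthalen-1-ol
Conditions: Pd(OAc)2, SPhos, K3PO4, PhMe–H2O (degassed), 90 °C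
Reagents that add atoms: none
Why: Suzuki–Miyaura coupling forming the B-C4–C-C1 bond; the bulky, electron-rich SPhos ligand promotes oxidative addition into the electron-rich naphthyl bromide and reductive elimination of the hindered 1,1'-binaphthyl-type biaryl. The free naphthol of 18 is carried as its phenoxide under degassed conditions.

Step 15
Reactants: 21 4-{1-(benzyloxy)-4-[4-(benzyloxy)-5-methoxynaphthalen-1-yl]-8-methoxynaphthalen-2-yl}-8-methoxynaphthalen-1-ol
Product: 22 2,4-bis(4-hydroxy-5-methoxynaphthalen-1-yl)-8-methoxynaphthalen-1-ol (target)
Conditions: H2 (1 atm), Pd/C, EtOAc–MeOH, rt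
Reagents that add atoms: none
Why: Catalytic hydrogenolysis of two aryl benzyl ethers; 21 has no other reducible group and naphthalene rings are not hydrogenated at 1 atm and room temperature. The product is worked up under inert gas because the tris-naphthol is easily oxidised.

## Compound list

1 | naphthalene-1,8-diol | Oc1cccc2cccc(O)c12 | starting material
2 | 8-methoxynaphthalen-1-ol | COc1cccc2cccc(O)c12 | intermediate
3 | 4-bromo-8-methoxynaphthalen-1-ol | COc1cccc2c(Br)ccc(O)c12 | intermediate
4 | 4-bromo-1-hydroxy-8-methoxynaphthalene-2-carbaldehyde | COc1cccc2c(Br)cc(C=O)c(O)c12 | intermediate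
5 | 1-(benzyloxy)-4-bromo-8-methoxynaphthalene-2-carbaldehyde | COc1cccc2c(Br)cc(C=O)c(OCc3ccccc3)c12 | intermediate
6 | 2-bromo-6-methoxybenzaldehyde | COc1cccc(Br)c1C=O | starting material
7 | 2-(2-bromo-6-methoxyphenyl)-1,3-dioxolane | COc1cccc(Br)c1C1OCCO1 | intermediate
8 | [2-(1,3-dioxolan-2-yl)-3-methoxyphenyl]magnesium bromide | COc1cccc([Mg]Br)c1C1OCCO1 | intermediate
9 | [1-(benzyloxy)-4-bromo-8-methoxynaphthalen-2-yl][2-(1,3-dioxolan-2-yl)-3-methoxyphenyl]methanol (racemic) | COc1cccc(C(O)c2cc(Br)c3cccc(OC)c3c2OCc2ccccc2)c1C1OCCO1 | intermediate
10 | [1-(benzyloxy)-4-bromo-8-methoxynaphthalen-2-yl][2-(1,3-dioxolan-2-yl)-3-methoxyphenyl]methanone | COc1cccc(C(=O)c2cc(Br)c3cccc(OC)c3c2OCc2ccccc2)c1C1OCCO1 | intermediate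
11 | 2-(2-{1-[1-(benzyloxy)-4-bromo-8-methoxynaphthalen-2-yl]ethenyl}-6-methoxyphenyl)-1,3-dioxolane | COc1cccc(C(=C)c2cc(Br)c3cccc(OC)c3c2OCc2ccccc2)c1C1OCCO1 | intermediate
12 | 2-{1-[1-(benzyloxy)-4-bromo-8-methoxynaphthalen-2-yl]ethenyl}-6-methoxybenzaldehyde | COc1cccc(C(=C)c2cc(Br)c3cccc(OC)c3c2OCc2ccccc2)c1C=O | intermediate
13 | 2-allyl-4,4,5,5-tetramethyl-1,3,2-dioxaborolane (allylboronic acid pinacol ester) | C=CCB1OC(C)(C)C(C)(C)O1 | starting material
14 | 2-{[1-(2-{1-[1-(benzyloxy)-4-bromo-8-methoxynaphthalen-2-yl]ethenyl}-6-methoxyphenyl)but-3-en-1-yl]oxy}-4,4,5,5-tetramethyl-1,3,2-dioxaborolane (racemic) | C=CCC(OB1OC(C)(C)C(C)(C)O1)c1c(OC)cccc1C(=C)c1cc(Br)c2cccc(OC)c2c1OCc1ccccc1 | intermediate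
15 | 1-(2-{1-[1-(benzyloxy)-4-bromo-8-methoxynaphthalen-2-yl]ethenyl}-6-methoxyphenyl)but-3-en-1-ol (racemic) | C=CCC(O)c1c(OC)cccc1C(=C)c1cc(Br)c2cccc(OC)c2c1OCc1ccccc1 | intermediate
16 | 1-(2-{1-[1-(benzyloxy)-4-bromo-8-methoxynaphthalen-2-yl]ethenyl}-6-methoxyphenyl)but-3-en-1-one | C=CCC(=O)c1c(OC)cccc1C(=C)c1cc(Br)c2cccc(OC)c2c1OCc1ccccc1 | intermediate
17 | 4-[1-(benzyloxy)-4-bromo-8-methoxynaphthalen-2-yl]-8-methoxynaphthalen-1(2H)-one | COc1cccc2c1C(=O)CC=C2c1cc(Br)c2cccc(OC)c2c1OCc1ccccc1 | intermediate
18 | 4-[1-(benzyloxy)-4-bromo-8-methoxynaphthalen-2-yl]-8-methoxynaphthalen-1-ol | COc1cccc2c(-c3cc(Br)c4cccc(OC)c4c3OCc3ccccc3)ccc(O)c12 | intermediate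
19 | 1-(benzyloxy)-4-bromo-8-methoxynaphthalene | COc1cccc2c(Br)ccc(OCc3ccccc3)c12 | intermediate
20 | 2-[4-(benzyloxy)-5-methoxynaphthalen-1-yl]-4,4,5,5-tetramethyl-1,3,2-dioxaborolane | COc1cccc2c(B3OC(C)(C)C(C)(C)O3)ccc(OCc3ccccc3)c12 | intermediate
21 | 4-{1-(benzyloxy)-4-[4-(benzyloxy)-5-methoxynaphthalen-1-yl]-8-methoxynaphthalen-2-yl}-8-methoxynaphthalen-1-ol | COc1cccc2c(-c3cc(-c4ccc(OCc5ccccc5)c5c(OC)cccc45)c4cccc(OC)c4c3OCc3ccccc3)ccc(O)c12 | intermediate
22 | 2,4-bis(4-hydroxy-5-methoxynaphthalen-1-yl)-8-methoxynaphthalen-1-ol | COc1cccc2c(-c3cc(-c4ccc(O)c5c(OC)cccc45)c4cccc(OC)c4c3O)ccc(O)c12 | target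

## Step count and least certain steps

Total: 15 steps. Longest linear sequence: 12 steps (1, 2, 3, 4, 6, 7, 8, 9, 10, 11, 14, 15) from naphthalene-1,8-diol. Steps 5, 12 and 13 lie on the two side branches.

**Step 11 (key step).** The allyl double bond may migrate into conjugation with the ketone, either during the work-up of step 10 or through ruthenium hydrides during metathesis. The isomer would then close a five-membered ring or stall. The ketone oxygen may also chelate the alkylidene and slow turnover, and intermolecular metathesis of the allyl groups may compete because the diarylethene is hindered. Fallback: set out from carbinol 15 and run the ring-closing metathesis at the alcohol oxidation level with the same catalyst in PhMe. This should give 4-[1-(benzyloxy)-4-bromo-8-methoxynaphthalen-2-yl]-8-methoxy-1,2-dihydronaphthalen-1-ol F1, in which no conjugating carbonyl is present during the closure. Oxidation of F1 with Dess–Martin periodinane then gives ketone 17, which tautomerises, and the route is rejoined at 18. This detour also avoids isolating the labile ketone 16.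

**Step 14.** Oxidative addition into the hindered, electron-rich bromide may be slow. Boronate 20 may lose boron by protonolysis in hot aqueous base, and the naphthoxide of 18 may bind palladium. Fallback: set out from 18 and benzylate the free naphthol (BnBr, K2CO3, DMF) to 1-(benzyloxy)-2-[4-(benzyloxy)-5-methoxynaphthalen-1-yl]-4-bromo-8-methoxynaphthalene F2. Bromide 19 is converted with n-BuLi at -78 °C and then ZnCl2 into [4-(benzyloxy)-5-methoxynaphthalen-1-yl]zinc chloride F3. Anhydrous Negishi coupling of F2 with F3 (Pd(OAc)2, RuPhos, THF, 60 °C) should give 1-(benzyloxy)-2,4-bis[4-(benzyloxy)-5-methoxynaphthalen-1-yl]-8-methoxynaphthalene F4. Hydrogenolysis of its three benzyl ethers over Pd/C returns to the route at the target 22.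

**Step 8.** Olefination of the di-ortho-substituted diaryl ketone may stall at slow oxaphosphetane formation. Fallback: set out from ketone 10 and add MeMgBr in the presence of CeCl3 (THF, -78 → 0 °C) to give 1-[1-(benzyloxy)-4-bromo-8-methoxynaphthalen-2-yl]-1-[2-(1,3-dioxolan-2-yl)-3-methoxyphenyl]ethan-1-ol F5. Dehydration with the Burgess reagent (PhMe, 50 °C) is a neutral syn elimination that has only the methyl hydrogens available, and it rejoins the route at the alkene acetal 11, which is hydrolysed to 12 as before.

**Step 3.** The magnesium may be held in a chelate between O1 and the peri methoxy oxygen, and the bromine lowers the nucleophilicity of the ring, so formylation may be slow. The intermediate hydroxymethyl naphthol may also condense with a second naphthol. Fallback: set out from 3 and acetylate (Ac2O, pyridine) to 4-bromo-8-methoxynaphthalen-1-yl acetate F6. A Fries rearrangement catalysed by Sc(OTf)3 (PhMe, 100 °C) can only go ortho, because C4 carries bromine, and should give 1-(4-bromo-1-hydroxy-8-methoxynaphthalen-2-yl)ethan-1-one F7. Benzylation (BnBr, K2CO3) gives 1-[1-(benzyloxy)-4-bromo-8-methoxynaphthalen-2-yl]ethan-1-one F8. Addition of Grignard reagent 8 to F8 in the presence of LaCl3·2LiCl, which suppresses enolisation, leads to the tertiary alcohol F5 described under step 8. Burgess dehydration then rejoins the route at 11.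

## Further compounds

F1 | step 11 | 4-[1-(benzyloxy)-4-bromo-8-methoxynaphthalen-2-yl]-8-methoxy-1,2-dihydronaphthalen-1-ol (racemic) | COc1cccc2c1C(O)CC=C2c1cc(Br)c2cccc(OC)c2c1OCc1ccccc1
F2 | step 14 | 1-(benzyloxy)-2-[4-(benzyloxy)-5-methoxynaphthalen-1-yl]-4-bromo-8-methoxynaphthalene | COc1cccc2c(-c3cc(Br)c4cccc(OC)c4c3OCc3ccccc3)ccc(OCc3ccccc3)c12
F3 | step 14 | [4-(benzyloxy)-5-methoxynaphthalen-1-yl]zinc chloride | COc1cccc2c([Zn]Cl)ccc(OCc3ccccc3)c12
F4 | step 14 | 1-(benzyloxy)-2,4-bis[4-(benzyloxy)-5-methoxynaphthalen-1-yl]-8-methoxynaphthalene | COc1cccc2c(-c3cc(-c4ccc(OCc5ccccc5)c5c(OC)cccc45)c4cccc(OC)c4c3OCc3ccccc3)ccc(OCc3ccccc3)c12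
F5 | step 8 | 1-[1-(benzyloxy)-4-bromo-8-methoxynaphthalen-2-yl]-1-[2-(1,3-dioxolan-2-yl)-3-methoxyphenyl]ethan-1-ol (racemic) | COc1cccc(C(C)(O)c2cc(Br)c3cccc(OC)c3c2OCc2ccccc2)c1C1OCCO1
F6 | step 3 | 4-bromo-8-methoxynaphthalen-1-yl acetate | COc1cccc2c(Br)ccc(OC(C)=O)c12
F7 | step 3 | 1-(4-bromo-1-hydroxy-8-methoxynaphthalen-2-yl)ethan-1-one | COc1cccc2c(Br)cc(C(C)=O)c(O)c12
F8 | step 3 | 1-[1-(benzyloxy)-4-bromo-8-methoxynaphthalen-2-yl]ethan-1-one | COc1cccc2c(Br)cc(C(C)=O)c(OCc3ccccc3)c12
A1 | alternative 1 | 2,4-bis[5-acetoxy-4-(benzyloxy)naphthalen-1-yl]-1-(benzyloxy)-8-methoxynaphthalene | COc1cccc2c(-c3ccc(OCc4ccccc4)c4c(OC(C)=O)cccc34)cc(-c3ccc(OCc4ccccc4)c4c(OC(C)=O)cccc34)c(OCc3ccccc3)c12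
A2 | alternative 1 | 1-(benzyloxy)-2,4-bis[4-(benzyloxy)-2-(3-carboxyprop-1-en-1-yl)phenyl]-8-methoxynaphthalene (alkene geometry not fixed) | COc1cccc2c(-c3ccc(OCc4ccccc4)cc3C=CCC(=O)O)cc(-c3ccc(OCc4ccccc4)cc3C=CCC(=O)O)c(OCc3ccccc3)c12
A3 | alternative 2 | 5,7-bis[4-(benzyloxy)-5-methoxynaphthalen-1-yl]-8-[tert-butyl(dimethyl)silyloxy]-3,4-dihydronaphthalen-1(2H)-one | O=C1CCCc2c(-c3ccc(OCc4ccccc4)c4c(OC)cccc34)cc(-c3ccc(OCc4ccccc4)c4c(OC)cccc34)c(O[Si](C)(C)C(C)(C)C)c12
A4 | alternative 2 | 3-{1-[4-(benzyloxy)-5-methoxynaphthalen-1-yl]ethenyl}-2-{2-[4-(benzyloxy)-5-methoxynaphthalen-1-yl]-1-[tert-butyl(dimethyl)silyloxy]ethenyl}cyclohex-2-en-1-one (enol ether geometry not fixed) | O=C1CCCC(C(=C)c2ccc(OCc3ccccc3)c3c(OC)cccc23)=C1C(O[Si](C)(C)C(C)(C)C)=Cc1ccc(OCc2ccccc2)c2c(OC)cccc12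
A5 | alternative 3 | 1-(benzyloxy)-2,4-bis(4-hydroxy-5-methoxynaphthalen-1-yl)-8-methoxynaphthalene | COc1cccc2c(-c3cc(-c4ccc(O)c5c(OC)cccc45)c4cccc(OC)c4c3OCc3ccccc3)ccc(O)c12
A6 | alternative 3 | 1-(benzyloxy)-2,4-bis{1,4-bis[tert-butyl(dimethyl)silyloxy]buta-1,3-dien-1-yl}-8-methoxynaphthalene (diene geometry not fixed) | COc1cccc2c(C(O[Si](C)(C)C(C)(C)C)=CC=CO[Si](C)(C)C(C)(C)C)cc(C(O[Si](C)(C)C(C)(C)C)=CC=CO[Si](C)(C)C(C)(C)C)c(OCc3ccccc3)c12
A7 | alternative 3 | 3-methoxybenzyne (1,2-didehydro-3-methoxybenzene) | COC1=CC=CC#C1
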